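**Strategy.** The target, quercetin 4'-O-sulfate, is reached from a flavone whose ring C is cut at C4a–C4, C4–C3 and O1–C2. The route exploits the fact that C4 is an isolated carbonyl carbon flanked by C4a of ring A and by the C3–C2 pair that carries ring B, while O1 sits ortho to C4a. A palladium-catalysed carbonylative annulation therefore stitches a benzyl-protected 2-iodophenol (ring A), carbon monoxide and a ring B arylacetylene into ring C in one operation. The alkyne already bears the 4'-sulfate as an amine-stable neopentyl diester. The 3-hydroxyl is added afterwards by epoxidation of the C2–C3 double bond, and deprotection releases the sulfate.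

Key step: step 7

Assumption: the target is taken as drawn, the free hydrogen sulfate at O4'; it is liberated from its sodium salt in the last step. Flavone numbering (O1, C2, C3, C4, C4a, C5–C8, C8a, ring B primed) is used. The target has no stereocenter; the epoxide formed in step 8 is racemic and its stereocenters vanish in the same step.

Step 1
Reactants: 1 3,5-bis(benzyloxy)phenol
Product: 2 3,5-bis(benzyloxy)-2-iodophenol
Conditions: I2 (1.05 equiv), NaHCO3, THF–H2O (1:1), 0 °C, dark
Reagents that add atoms: iodine, II
Why: Electrophilic aromatic iodination of the phenoxide should go to C2, ortho to the hydroxyl and para to a benzyloxy group, because C4 is shielded by two flanking benzyloxy groups, the site preference known for 3-alkoxyphenols under aqueous bicarbonate.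

Step 2
Reactants: 3 neopentyl alcohol
Product: 4 neopentyl chlorosulfate
Conditions: SO2Cl2, pyridine, Et2O, −78 °C to rt
Reagents that add atoms: sulfuryl chloride, O=S(=O)(Cl)Cl
Why: Chlorosulfonylation of a primary alcohol by sulfuryl chloride with pyridine as HCl acceptor, in which the neopentyl group blocks SN2 collapse of the chlorosulfate to the alkyl chloride.

Step 3
Reactants: 5 2-(benzyloxy)phenol
Product: 6 2-(benzyloxy)-4-bromophenol
Conditions: NBS (1.0 equiv), MeCN, −20 to 0 °C
Reagents that add atoms: N-bromosuccinimide, O=C1CCC(=O)N1Br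
Why: Electrophilic aromatic bromination goes para to the free hydroxyl, the stronger activating group, as with guaiacol.

Step 4
Reactants: 6 2-(benzyloxy)-4-bromophenol; 4 neopentyl chlorosulfate
Product: 8 2-(benzyloxy)-4-bromophenyl neopentyl sulfate, via sodium phenoxide 7 (not isolated)
Conditions: NaH, THF, 0 °C; then 4, 0 °C to rt
Reagents that add atoms: none
Why: O-Sulfonylation of the sodium phenoxide by the chlorosulfate gives the aryl alkyl sulfate diester, a standard way to install a neopentyl-protected sulfate.

Step 5
Reactants: 8 2-(benzyloxy)-4-bromophenyl neopentyl sulfate; 9 trimethylsilylacetylene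
Product: 10 2-(benzyloxy)-4-[(trimethylsilyl)ethynyl]phenyl neopentyl sulfate
Conditions: PdCl2(PPh3)2 (3 mol %), CuI (5 mol %), Et3N, THF, 65 °C, sealed vessel
Reagents that add atoms: none
Why: Sonogashira coupling of an aryl bromide activated by the para sulfonyloxy group; the sulfate diester is inert to zerovalent palladium and to the tertiary amine.

Step 6
Reactants: 10 2-(benzyloxy)-4-[(trimethylsilyl)ethynyl]phenyl neopentyl sulfate
Product: 11 2-(benzyloxy)-4-ethynylphenyl neopentyl sulfate
Conditions: K2CO3 (0.2 equiv), MeOH–CH2Cl2, 0 °C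
Reagents that add atoms: none
Why: Protodesilylation of the alkynylsilane by catalytic methoxide is fast at 0 °C, so the exposure of the hindered sulfate diester to base stays brief.

Step 7
Reactants: 2 3,5-bis(benzyloxy)-2-iodophenol; 12 carbon monoxide; 11 2-(benzyloxy)-4-ethynylphenyl neopentyl sulfate
Product: 15 5,7,3'-tri-O-benzylluteolin 4'-(neopentyl sulfate), via aryl ynone 13 (not isolated), via enaminone 14 (not isolated)
Conditions: PdCl2(PPh3)2 (5 mol %), CO (10 bar), Et2NH–THF (1:1), 60 °C
Reagents that add atoms: none
Why: Zerovalent palladium, formed from PdCl2(PPh3)2 under amine and CO, adds oxidatively to the C–I bond of 2, CO inserts to give the aroyl complex of divalent palladium, and alkynyl transfer from 11 followed by reductive elimination forms C4a–C4 and C4–C3 in ynone 13. Diethylamine then adds to 13 in conjugate fashion to give enaminone 14, and the ortho hydroxyl attacks the amine-bearing carbon C2 and expels diethylamine, forming O1–C2. The closest known reaction type is the carbonylative coupling–cyclisation of 2-iodophenols with terminal arylalkynes in secondary amines, which gives flavones. Ring C closes in a 6-endo mode, formally 6-endo-dig on the ynone and in practice a 6-endo-trig addition–elimination on the enaminone, and no stereocenter is formed. The step needs carbonylative coupling to win over direct coupling and six-membered closure over five-membered closure: the iodine flanked by hydroxyl and benzyloxy groups gives a hindered aryl palladium species that takes up CO before it meets the alkyne, copper is left out and CO is kept under pressure, and the enaminone leaves C2 as the only electrophilic carbon within reach of the phenol, so neither benzofuran nor aurone should form. The hindered neopentyl sulfate diester and the 3'-benzyl ether should pass through the amine medium unchanged.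

Step 8
Reactants: 15 5,7,3'-tri-O-benzylluteolin 4'-(neopentyl sulfate)
Product: 17 5,7,3'-tri-O-benzylquercetin 4'-(neopentyl sulfate), via flavone 2,3-epoxide 16 (not isolated)
Conditions: dimethyldioxirane (acetone solution), CH2Cl2, 0 °C; then p-TsOH·H2O (cat.), CH2Cl2, rt
Reagents that add atoms: dimethyldioxirane, CC1(C)OO1
Why: Epoxidation of the C2–C3 enol ether double bond, the only electron-rich alkene, followed by acid opening at C2 to an oxocarbenium ion that loses H3, is the known epoxidation–isomerisation of flavones to 3-hydroxyflavones.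

Step 9
Reactants: 17 5,7,3'-tri-O-benzylquercetin 4'-(neopentyl sulfate)
Product: 18 sodium 5,7,3'-tri-O-benzylquercetin 4'-sulfate
Conditions: NaN3 (3 equiv), DMF, 70 °C
Reagents that add atoms: sodium azide, [Na+].[N-]=[N+]=[N-]
Why: SN2 displacement at the neopentyl carbon by azide with the aryl sulfate monoanion as leaving group is the standard release of neopentyl-protected sulfates, and doing it while O3' is still benzylated prevents attack of a free neighbouring phenol on the diester.

Step 10
Reactants: 18 sodium 5,7,3'-tri-O-benzylquercetin 4'-sulfate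
Product: 19 sodium quercetin 4'-sulfate
Conditions: H2 (1 atm), Pd/C (10 wt %), MeOH–THF, rt
Reagents that add atoms: none
Why: Catalytic hydrogenolysis cleaves the three aryl benzyl ethers, while aryl sulfate salts and the flavonol core are stable to hydrogen over Pd/C at ambient pressure and temperature.

Step 11
Reactants: 19 sodium quercetin 4'-sulfate
Product: 20 quercetin 4'-(hydrogen sulfate)
Conditions: Dowex 50WX8 (H+ form), H2O–MeOH, 0 °C; immediate freeze-drying
Reagents that add atoms: none
Why: Cation exchange on a sulfonic acid resin replaces Na+ by H+, and the eluate should be kept cold and freeze-dried at once because aryl hydrogen sulfates hydrolyse slowly in their own acid.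

**Compound list**

1 | 3,5-bis(benzyloxy)phenol | Oc1cc(OCc2ccccc2)cc(OCc2ccccc2)c1 | starting material
2 | 3,5-bis(benzyloxy)-2-iodophenol | Oc1cc(OCc2ccccc2)cc(OCc2ccccc2)c1I | intermediate
3 | neopentyl alcohol (2,2-dimethylpropan-1-ol) | CC(C)(C)CO | starting material
4 | neopentyl chlorosulfate | CC(C)(C)COS(=O)(=O)Cl | intermediate
5 | 2-(benzyloxy)phenol | Oc1ccccc1OCc1ccccc1 | starting material
6 | 2-(benzyloxy)-4-bromophenol | Oc1ccc(Br)cc1OCc1ccccc1 | intermediate
7 | sodium 2-(benzyloxy)-4-bromophenoxide | [Na+].[O-]c1ccc(Br)cc1OCc1ccccc1 | intermediate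
8 | 2-(benzyloxy)-4-bromophenyl neopentyl sulfate | CC(C)(C)COS(=O)(=O)Oc1ccc(Br)cc1OCc1ccccc1 | intermediate
9 | trimethylsilylacetylene | C#C[Si](C)(C)C | starting material
10 | 2-(benzyloxy)-4-[(trimethylsilyl)ethynyl]phenyl neopentyl sulfate | CC(C)(C)COS(=O)(=O)Oc1ccc(C#C[Si](C)(C)C)cc1OCc1ccccc1 | intermediate
11 | 2-(benzyloxy)-4-ethynylphenyl neopentyl sulfate | C#Cc1ccc(OS(=O)(=O)OCC(C)(C)C)c(OCc2ccccc2)c1 | intermediate
12 | carbon monoxide | [C-]#[O+] | starting material
13 | aryl ynone, 1-[2,4-bis(benzyloxy)-6-hydroxyphenyl]-3-[3-(benzyloxy)-4-(neopentyloxysulfonyloxy)phenyl]prop-2-yn-1-one | O=C(C#Cc1ccc(OS(=O)(=O)OCC(C)(C)C)c(OCc2ccccc2)c1)c1c(O)cc(OCc2ccccc2)cc1OCc1ccccc1 | intermediate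
14 | enaminone, (E)-1-[2,4-bis(benzyloxy)-6-hydroxyphenyl]-3-[3-(benzyloxy)-4-(neopentyloxysulfonyloxy)phenyl]-3-(diethylamino)prop-2-en-1-one (either alkene isomer would cyclise) | O=C(/C=C(/N(CC)CC)c1ccc(OS(=O)(=O)OCC(C)(C)C)c(OCc2ccccc2)c1)c1c(O)cc(OCc2ccccc2)cc1OCc1ccccc1 | intermediate
15 | 5,7,3'-tri-O-benzylluteolin 4'-(neopentyl sulfate) | O=c1cc(-c2ccc(OS(=O)(=O)OCC(C)(C)C)c(OCc3ccccc3)c2)oc2cc(OCc3ccccc3)cc(OCc3ccccc3)c12 | intermediate
16 | racemic 2,3-epoxide of 15 (oxirane cis-fused to ring C, one enantiomer drawn) | O=C1[C@@H]2O[C@]2(c2ccc(OS(=O)(=O)OCC(C)(C)C)c(OCc3ccccc3)c2)Oc2cc(OCc3ccccc3)cc(OCc3ccccc3)c21 | intermediate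
17 | 5,7,3'-tri-O-benzylquercetin 4'-(neopentyl sulfate) | O=c1c(O)c(-c2ccc(OS(=O)(=O)OCC(C)(C)C)c(OCc3ccccc3)c2)oc2cc(OCc3ccccc3)cc(OCc3ccccc3)c12 | intermediate
18 | sodium 5,7,3'-tri-O-benzylquercetin 4'-sulfate | O=c1c(O)c(-c2ccc(OS(=O)(=O)[O-])c(OCc3ccccc3)c2)oc2cc(OCc3ccccc3)cc(OCc3ccccc3)c12.[Na+] | intermediate
19 | sodium quercetin 4'-sulfate | O=c1c(O)c(-c2ccc(OS(=O)(=O)[O-])c(O)c2)oc2cc(O)cc(O)c12.[Na+] | intermediate
20 | quercetin 4'-(hydrogen sulfate) | O=c1c(O)c(-c2ccc(OS(=O)(=O)O)c(O)c2)oc2cc(O)cc(O)c12 | target

**Step count.** 11 steps in total. The longest linear sequence is 9 steps (steps 3 to 11, from 5); ring A iodide 2 and chlorosulfate 4 are each one step from their starting materials.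

**Steps most likely to fail**

1. Step 7. The aroyl palladium intermediate may be intercepted by diethylamine to give an amide. The alkyne may also couple before CO is taken up and then close to a five-membered ring. Slow oxidative addition at the hindered iodide would favour both diversions. The fallback sets out from 1 and comes back at 13; it brings C4 in as a formyl carbon and uses neither palladium nor CO. Magnesium-mediated ortho-formylation of 1 (MgCl2, Et3N, paraformaldehyde, MeCN, reflux) should give 2-hydroxy-4,6-bis(benzyloxy)benzaldehyde F1. Alkyne 11 would be deprotonated with LiN(iPr)2 in THF at −78 °C to its lithium acetylide F2. F1 would be added to 2.2 equiv of F2; the first equivalent only deprotonates the phenol and returns as 11 on work-up. After an NH4Cl quench this should give the racemic propargylic alcohol F3. MnO2 in CH2Cl2 should oxidise F3 to ynone 13, here isolated. Et2NH in EtOH at room temperature would then close 13 to 15 through 14, as in the main route.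

2. Step 8. The dioxirane may oxidise benzylic C–H bonds or electron-rich ring A instead of the C2–C3 double bond, or the epoxide may contract ring C during acid opening. The fallback sets out from 15 and comes back at 17; it replaces electrophilic oxidation by an anionic hydroxylation at C3. Deprotonation of 15 at C3 with LiN(iPr)2 in THF at −78 °C would give the 3-lithioflavone F4. Quenching with B(OMe)3 and then AcOH should give the dimethyl flavon-3-ylboronate F5. Oxidation of F5 with H2O2 in the same flask should give 17.

3. Step 1. Iodination may occur at C4 between the two benzyloxy groups, or twice at C2 and C6, to give a mixture that is costly to separate. The fallback sets out from 1 and comes back at 2; it fixes the site by directed ortho-metalation. Carbamoylation of 1 (ClCONEt2, K2CO3, MeCN, reflux) should give 3,5-bis(benzyloxy)phenyl N,N-diethylcarbamate F6. s-BuLi and TMEDA in THF at −78 °C would lithiate between the carbamate and a benzyloxy group to give the 2-lithio carbamate F7, kept cold to avoid acyl migration. Iodine would convert F7 into 3,5-bis(benzyloxy)-2-iodophenyl N,N-diethylcarbamate F8. Reductive cleavage of the carbamate with Cp2Zr(H)Cl in THF at room temperature should release 2 without touching the aryl iodide.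

**Further compounds**

F1 | step 7 | 2-hydroxy-4,6-bis(benzyloxy)benzaldehyde | O=Cc1c(O)cc(OCc2ccccc2)cc1OCc1ccccc1
F2 | step 7 | lithium acetylide of 11 | [Li]C#Cc1ccc(OS(=O)(=O)OCC(C)(C)C)c(OCc2ccccc2)c1
F3 | step 7 | racemic 1-[2,4-bis(benzyloxy)-6-hydroxyphenyl]-3-[3-(benzyloxy)-4-(neopentyloxysulfonyloxy)phenyl]prop-2-yn-1-ol | OC(C#Cc1ccc(OS(=O)(=O)OCC(C)(C)C)c(OCc2ccccc2)c1)c1c(O)cc(OCc2ccccc2)cc1OCc1ccccc1
F4 | step 8 | 3-lithio derivative of 15 | [Li]c1c(-c2ccc(OS(=O)(=O)OCC(C)(C)C)c(OCc3ccccc3)c2)oc2cc(OCc3ccccc3)cc(OCc3ccccc3)c2c1=O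
F5 | step 8 | dimethyl boronate of 15 at C3 | COB(OC)c1c(-c2ccc(OS(=O)(=O)OCC(C)(C)C)c(OCc3ccccc3)c2)oc2cc(OCc3ccccc3)cc(OCc3ccccc3)c2c1=O
F6 | step 1 | 3,5-bis(benzyloxy)phenyl N,N-diethylcarbamate | CCN(CC)C(=O)Oc1cc(OCc2ccccc2)cc(OCc2ccccc2)c1
F7 | step 1 | 3,5-bis(benzyloxy)-2-lithiophenyl N,N-diethylcarbamate | CCN(CC)C(=O)Oc1cc(OCc2ccccc2)cc(OCc2ccccc2)c1[Li]
F8 | step 1 | 3,5-bis(benzyloxy)-2-iodophenyl N,N-diethylcarbamate | CCN(CC)C(=O)Oc1cc(OCc2ccccc2)cc(OCc2ccccc2)c1I
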